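Everything rests on cutting the C3–C4 bond of the tetrahydrofuran ring (O1, C2 aryl, C3 CH2OH, C4 aroyl, C5H2). The feature exploited is the C3–CH2OH unit, which is what remains when a terminal epoxide is opened to a carbon radical. It sits next to C4, whose exocyclic carbon bears an aryl group and maps onto the far end of an arylalkyne. One Cp2TiCl operation opens the epoxide, closes the ring 5-exo-dig, forms C3–C4 and sets C3 trans to C2. The substrate is an aryl(oxiranyl)methyl 3-arylprop-2-ynyl ether that is stereodefined only at C2. Benzylic hydration, oxidation, C4 equilibration and hydrogenolysis finish the synthesis.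

Key step: step 9

Remark: ring atoms are numbered O1, C2 (aryl), C3 (CH2OH), C4 (aroyl), C5 (CH2); read this way the target is (2S,3R,4S), that is 2,3-trans and 3,4-trans; Ar = 4-(benzyloxy)-3,5-dimethoxyphenyl.

Step 1
Reactants: 1 syringaldehyde (4-hydroxy-3,5-dimethoxybenzaldehyde)
Product: 2 4-(benzyloxy)-3,5-dimethoxybenzaldehyde
Conditions: BnBr, K2CO3, DMF, 60 °C
Reagents that add atoms: benzyl bromide, BrCc1ccccc1
Why: Williamson O-alkylation of the phenoxide, which leaves the aldehyde alone and installs a group that survives every step up to the final hydrogenolysis.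

Step 2
Reactants: 2 4-(benzyloxy)-3,5-dimethoxybenzaldehyde; 3 vinylmagnesium bromide
Product: 5 rac-1-[4-(benzyloxy)-3,5-dimethoxyphenyl]prop-2-en-1-ol, via BrMg alkoxide 4 (not isolated)
Conditions: THF, −78 → 0 °C; sat. aq NH4Cl
Reagents that add atoms: none
Why: Grignard 1,2-addition to a non-enolisable aromatic aldehyde; the carbinol centre forms racemic and is resolved in step 3.

Step 3
Reactants: 5 rac-1-[4-(benzyloxy)-3,5-dimethoxyphenyl]prop-2-en-1-ol
Product: 6 (S)-1-[4-(benzyloxy)-3,5-dimethoxyphenyl]prop-2-en-1-ol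
Conditions: Ti(OiPr)4 (20 mol %), L-(+)-DIPT (24 mol %), t-BuOOH (0.6 equiv), 4 Å MS, CH2Cl2, −20 °C
Reagents that add atoms: none
Why: Sharpless kinetic resolution: with L-(+)-DIPT the (R)-carbinol is the fast-reacting enantiomer and is removed as its anti epoxy alcohol, so carrying the oxidation slightly past half conversion should leave the (S)-carbinol, the future C2 centre, in high enantiomeric purity.

Step 4
Reactants: 7 4-bromo-2,6-dimethoxyphenol
Product: 8 2-(benzyloxy)-5-bromo-1,3-dimethoxybenzene
Conditions: BnBr, K2CO3, DMF, 60 °C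
Reagents that add atoms: benzyl bromide, BrCc1ccccc1
Why: Williamson O-alkylation of the phenoxide, which removes the acidic OH before the cross-coupling.

Step 5
Reactants: 8 2-(benzyloxy)-5-bromo-1,3-dimethoxybenzene; 9 propargyl alcohol
Product: 10 3-[4-(benzyloxy)-3,5-dimethoxyphenyl]prop-2-yn-1-ol
Conditions: Pd(PhCN)2Cl2 (3 mol %), P(t-Bu)3·HBF4 (6 mol %), CuI (2 mol %), i-Pr2NH, dioxane, rt → 45 °C
Reagents that add atoms: none
Why: Sonogashira coupling in which the bulky, electron-rich phosphine lets zerovalent palladium insert into the electron-rich aryl bromide under mild conditions, and the free propargylic OH is tolerated.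

Step 6
Reactants: 10 3-[4-(benzyloxy)-3,5-dimethoxyphenyl]prop-2-yn-1-ol
Product: 11 2-(benzyloxy)-5-(3-bromoprop-1-yn-1-yl)-1,3-dimethoxybenzene
Conditions: CBr4, PPh3, CH2Cl2, 0 °C
Reagents that add atoms: carbon tetrabromide, BrC(Br)(Br)Br
Why: Appel bromination (SN2 on the alkoxyphosphonium ion) under neutral conditions that leave the alkyne and the benzyl ether untouched.

Step 7
Reactants: 6 (S)-1-[4-(benzyloxy)-3,5-dimethoxyphenyl]prop-2-en-1-ol; 11 2-(benzyloxy)-5-(3-bromoprop-1-yn-1-yl)-1,3-dimethoxybenzene
Product: 13 (S)-1-Ar-prop-2-enyl 3-Ar-prop-2-ynyl ether, via Na alkoxide 12 (not isolated)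
Conditions: NaH, THF–DMF, 0 °C; 11, Bu4NI (cat.), 0 °C → rt
Reagents that add atoms: none
Why: Williamson ether synthesis by SN2 attack on a primary propargylic bromide; no bond to the stereocentre is broken, so the (S) configuration is carried over, and the low temperature avoids base-induced isomerisation of the allylic alkoxide or of the propargyl ether.

Step 8
Reactants: 13 (S)-1-Ar-prop-2-enyl 3-Ar-prop-2-ynyl ether
Product: 14 Ar(oxiran-2-yl)methyl 3-Ar-prop-2-ynyl ether (benzylic centre unchanged in space and now labelled R because the oxirane carbon outranks aryl; both epimers at the oxirane carbon)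
Conditions: m-CPBA (2.5 equiv), CH2Cl2, 0 °C → rt
Reagents that add atoms: m-CPBA, O=C(OO)c1cccc(Cl)c1
Why: Prilezhaev epoxidation of the only alkene, which is far more nucleophilic toward a peracid than the aryl alkyne; no facial control is sought because the oxirane carbon becomes a planar radical in step 9, so both epimers are carried on together.

Step 9
Reactants: 14 Ar(oxiran-2-yl)methyl 3-Ar-prop-2-ynyl ether
Product: 18 [(2S,3R)-2-Ar-4-(Ar-methylidene)oxolan-3-yl]methanol (E/Z mixture), via Cp2Ti(Cl)O-alkyl radical 15 (not isolated), via vinyl radical 16 (not isolated), via Cp2Ti(Cl) alkoxide 17 (not isolated)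
Conditions: Cp2TiCl2 (2.5 equiv), Zn dust, THF, rt (green Cp2TiCl); added slowly to 14 in THF (0.02 M), rt; cold 0.5 M HCl
Reagents that add atoms: none
Why: Single-electron transfer from Cp2TiCl (trivalent titanium) breaks the C3–O bond of the terminal epoxide and leaves the secondary radical 15 with the titanium alkoxide on the future CH2OH carbon; this is the Nugent–RajanBabu reductive epoxide opening, and its use on epoxy propargyl ethers to build 3-(hydroxymethyl)tetrahydrofurans is established chemistry. Radical 15 adds to the near alkyne carbon in a 5-exo-dig closure of the ring O1–C2–C3–C4–C5, which forms C3–C4 and places the unpaired electron on the aryl-bearing carbon as the conjugated vinyl radical 16. Radical 16 takes hydrogen from THF, or is captured by a second Cp2TiCl and protonated at work-up, to give alkoxide 17, so two equivalents of titanium are budgeted per epoxide. C3 is planar in 15, so both oxirane epimers converge, and the new C3 centre is set by the existing C2 centre: in a Beckwith–Houk-type transition state the C2 aryl group and the CH2OTi arm both take pseudo-equatorial positions, which should give the 2,3-trans (2S,3R) ring. The step needs three selectivities: opening toward the secondary rather than the primary radical (secured by radical stability), exo rather than 6-endo attack (secured by the short oxygen tether and the aryl stabilisation of the exo vinyl radical), and cyclisation ahead of titanium-induced deoxygenation back to the allyl ether (secured by the fast aryl alkyne acceptor and by slow addition, which keeps Cp2TiCl dilute). The alkene geometry is irrelevant because both sp2 carbons are re-hybridised in steps 11 and 12.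

Step 10
Reactants: 18 [(2S,3R)-2-Ar-4-(Ar-methylidene)oxolan-3-yl]methanol
Product: 19 benzyl [(2S,3R)-2-Ar-4-(Ar-methylidene)oxolan-3-yl]methyl carbonate
Conditions: CbzCl, pyridine, DMAP (cat.), CH2Cl2, 0 °C → rt
Reagents that add atoms: benzyl chloroformate, O=C(Cl)OCc1ccccc1
Why: Chloroformate acylation of the primary alcohol; the mask stops a 3,4-cis keto alcohol from hiding as a cis-fused bicyclic hemiketal during the C4 equilibration of step 12, and a benzyl carbonate is chosen because it leaves in the same hydrogenolysis as the aryl benzyl ethers.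

Step 11
Reactants: 19 benzyl [(2S,3R)-2-Ar-4-(Ar-methylidene)oxolan-3-yl]methyl carbonate
Product: 21 benzyl {(2S,3R)-2-Ar-4-[Ar(hydroxy)methyl]oxolan-3-yl}methyl carbonate (mixture at C4 and at the carbinol carbon), via benzylic borane 20 (not isolated)
Conditions: BH3·THF (3 equiv), THF, 0 °C → rt; H2O, then NaBO3·4H2O, rt
Reagents that add atoms: NaBO3·4H2O (peroxoborate dimer, lattice water omitted), [Na+].[Na+].O[B-]1(O)OO[B-](O)(O)OO1
Why: Brown hydroboration–oxidation: syn addition puts boron on the less substituted benzylic alkene carbon and hydrogen on C4, and perborate replaces boron by OH with retention under conditions mild enough for the carbonate; the two new centres need no control because the carbinol is oxidised and C4 is equilibrated in step 12.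

Step 12
Reactants: 21 benzyl {(2S,3R)-2-Ar-4-[Ar(hydroxy)methyl]oxolan-3-yl}methyl carbonate
Product: 23 benzyl [(2S,3R,4S)-2-Ar-4-(Ar-carbonyl)oxolan-3-yl]methyl carbonate, via C4-epimeric ketones 22 (not isolated)
Conditions: Dess–Martin periodinane, CH2Cl2, 0 °C → rt; aqueous wash; crude 22, DBU, toluene, 50 °C
Reagents that add atoms: none
Why: Dess–Martin oxidation gives the aryl ketone and DBU then epimerises C4 through the enolate under thermodynamic control, moving the aroyl group trans to the C3 side chain to give the all-trans (2S,3R,4S) ring, while C2 and C3 carry no acidic hydrogen and an aprotic amine base gives loss of the C5–O1 alkoxide (ring opening) little chance.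

Step 13
Reactants: 23 benzyl [(2S,3R,4S)-2-Ar-4-(Ar-carbonyl)oxolan-3-yl]methyl carbonate
Product: 25 [(2S,3R,4S)-2-(4-hydroxy-3,5-dimethoxyphenyl)-3-(hydroxymethyl)oxolan-4-yl](4-hydroxy-3,5-dimethoxyphenyl)methanone (target), via carbonic acid monoester 24 (not isolated)
Conditions: H2 (1 atm), 10% Pd/C, EtOAc–EtOH, rt, stopped as soon as debenzylation is complete
Reagents that add atoms: none
Why: Catalytic hydrogenolysis: hindered aryl benzyl ethers and a benzyl carbonate are among the most quickly cleaved O-benzyl groups, the carbonic acid monoester loses CO2 by itself, and a short reaction under neutral conditions should spare the electron-rich aryl ketone and the benzylic C2–O1 bond, so no stereocentre is touched.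

Compound list
1 | syringaldehyde | COc1cc(C=O)cc(OC)c1O | starting material
2 | 4-(benzyloxy)-3,5-dimethoxybenzaldehyde | COc1cc(C=O)cc(OC)c1OCc1ccccc1 | intermediate
3 | vinylmagnesium bromide | C=C[Mg]Br | starting material
4 | BrMg alkoxide of 5 | C=CC(O[Mg]Br)c1cc(OC)c(OCc2ccccc2)c(OC)c1 | intermediate
5 | rac-1-[4-(benzyloxy)-3,5-dimethoxyphenyl]prop-2-en-1-ol | C=CC(O)c1cc(OC)c(OCc2ccccc2)c(OC)c1 | intermediate
6 | (S)-1-[4-(benzyloxy)-3,5-dimethoxyphenyl]prop-2-en-1-ol | C=C[C@H](O)c1cc(OC)c(OCc2ccccc2)c(OC)c1 | intermediate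
7 | 4-bromo-2,6-dimethoxyphenol | COc1cc(Br)cc(OC)c1O | starting material
8 | 2-(benzyloxy)-5-bromo-1,3-dimethoxybenzene | COc1cc(Br)cc(OC)c1OCc1ccccc1 | intermediate
9 | propargyl alcohol | C#CCO | starting material
10 | 3-[4-(benzyloxy)-3,5-dimethoxyphenyl]prop-2-yn-1-ol | COc1cc(C#CCO)cc(OC)c1OCc1ccccc1 | intermediate
11 | 2-(benzyloxy)-5-(3-bromoprop-1-yn-1-yl)-1,3-dimethoxybenzene | COc1cc(C#CCBr)cc(OC)c1OCc1ccccc1 | intermediate
12 | Na alkoxide of 6 | [Na+].C=C[C@H]([O-])c1cc(OC)c(OCc2ccccc2)c(OC)c1 | intermediate
13 | (S)-1-Ar-prop-2-enyl 3-Ar-prop-2-ynyl ether | COc1cc(C#CCO[C@H](c2cc(OC)c(OCc3ccccc3)c(OC)c2)C=C)cc(OC)c1OCc1ccccc1 | intermediate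
14 | (R)-Ar(oxiran-2-yl)methyl 3-Ar-prop-2-ynyl ether, both epimers at the oxirane carbon | COc1cc(C#CCO[C@H](c2cc(OC)c(OCc3ccccc3)c(OC)c2)C2CO2)cc(OC)c1OCc1ccccc1 | intermediate
15 | secondary C3 radical with a Cp2Ti(Cl)O group on the neighbouring CH2 | COc1cc(C#CCO[C@H](c2cc(OC)c(OCc3ccccc3)c(OC)c2)[CH]CO[Ti](Cl)(C2C=CC=C2)C2C=CC=C2)cc(OC)c1OCc1ccccc1 | intermediate
16 | cyclised alpha-aryl vinyl radical (2,3-trans oxolane) | COc1cc([C]=C2CO[C@H](c3cc(OC)c(OCc4ccccc4)c(OC)c3)[C@H]2CO[Ti](Cl)(C2C=CC=C2)C2C=CC=C2)cc(OC)c1OCc1ccccc1 | intermediate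
17 | Cp2Ti(Cl) alkoxide of 18 | COc1cc(C=C2CO[C@H](c3cc(OC)c(OCc4ccccc4)c(OC)c3)[C@H]2CO[Ti](Cl)(C2C=CC=C2)C2C=CC=C2)cc(OC)c1OCc1ccccc1 | intermediate
18 | [(2S,3R)-2-Ar-4-(Ar-methylidene)oxolan-3-yl]methanol, E/Z mixture | COc1cc(C=C2CO[C@H](c3cc(OC)c(OCc4ccccc4)c(OC)c3)[C@H]2CO)cc(OC)c1OCc1ccccc1 | intermediate
19 | benzyl [(2S,3R)-2-Ar-4-(Ar-methylidene)oxolan-3-yl]methyl carbonate | COc1cc(C=C2CO[C@H](c3cc(OC)c(OCc4ccccc4)c(OC)c3)[C@H]2COC(=O)OCc2ccccc2)cc(OC)c1OCc1ccccc1 | intermediate
20 | benzylic monoalkylborane from 19 (BH2 on the exocyclic carbon, H on C4) | COc1cc(C(B)C2CO[C@H](c3cc(OC)c(OCc4ccccc4)c(OC)c3)[C@H]2COC(=O)OCc2ccccc2)cc(OC)c1OCc1ccccc1 | intermediate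
21 | benzyl {(2S,3R)-2-Ar-4-[Ar(hydroxy)methyl]oxolan-3-yl}methyl carbonate, mixture at C4 and carbinol carbon | COc1cc(C(O)C2CO[C@H](c3cc(OC)c(OCc4ccccc4)c(OC)c3)[C@H]2COC(=O)OCc2ccccc2)cc(OC)c1OCc1ccccc1 | intermediate
22 | benzyl [(2S,3R)-2-Ar-4-(Ar-carbonyl)oxolan-3-yl]methyl carbonate, C4 epimers | COc1cc(C(=O)C2CO[C@H](c3cc(OC)c(OCc4ccccc4)c(OC)c3)[C@H]2COC(=O)OCc2ccccc2)cc(OC)c1OCc1ccccc1 | intermediate
23 | benzyl [(2S,3R,4S)-2-Ar-4-(Ar-carbonyl)oxolan-3-yl]methyl carbonate | COc1cc(C(=O)[C@@H]2CO[C@H](c3cc(OC)c(OCc4ccccc4)c(OC)c3)[C@H]2COC(=O)OCc2ccccc2)cc(OC)c1OCc1ccccc1 | intermediate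
24 | carbonic acid monoester of the target (CH2OCO2H, both phenols free) | COc1cc(C(=O)[C@@H]2CO[C@H](c3cc(OC)c(O)c(OC)c3)[C@H]2COC(=O)O)cc(OC)c1O | intermediate
25 | [(2S,3R,4S)-2-(4-hydroxy-3,5-dimethoxyphenyl)-3-(hydroxymethyl)oxolan-4-yl](4-hydroxy-3,5-dimethoxyphenyl)methanone | COc1cc(C(=O)[C@@H]2CO[C@H](c3cc(OC)c(O)c(OC)c3)[C@H]2CO)cc(OC)c1O | target

Total step count: 13. Longest linear sequence: 10 steps (1, 2, 3, 7, 8, 9, 10, 11, 12, 13); steps 4–6 form the three-step side branch that joins at step 7.

Steps most likely to fail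

**Step 9.** Several things could go wrong.
- The C3 radical could be intercepted before ring closure, either by hydrogen transfer or by capture at a second titanium centre followed by loss of the titanoxy group.
- Chloride could open the Lewis-acid-activated epoxide.
- The 2,3-trans preference could be weak.

The fallback makes the same radical by tin hydride chemistry instead of epoxide opening. It sets out from 13. OsO4 (cat.)/NMO dihydroxylates the vinyl group to the vicinal diol F1, and TBSCl/imidazole at 0 °C silylates only the primary hydroxyl to give the primary silyl ether F2. 1,1'-Thiocarbonyldiimidazole then converts the secondary alcohol into the imidazolylthiocarbonyl ester F3. Slow addition of Bu3SnH/AIBN in toluene at 80 °C causes Barton–McCombie-type C–O homolysis, the same 5-exo-dig closure and rapid hydrogen transfer from tin, giving the cyclised silyl ether F4. Bu4NF in THF removes the silyl group and the route is rejoined at 18.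

**Step 11.** Addition to the hindered trisubstituted alkene could be sluggish. Partial placement of boron on C4 would be followed by beta-alkoxy elimination and ring opening. The carbonate could also erode during oxidation.

The fallback replaces hydroboration by dihydroxylation and reductive deoxygenation, and sets out from 19. OsO4 (cat.)/NMO gives the C4-hydroxy benzylic diol F5. Parikh–Doering oxidation (SO3·pyridine, DMSO, Et3N) of the secondary benzylic alcohol gives the tertiary alpha-hydroxy ketone F6. SmI2 in THF–MeOH at −78 °C cleaves the C4–OH bond alpha to the ketone and the enolate is protonated. This delivers the ketone epimers 22, which receive the DBU treatment of step 12.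

**Step 8.** The electron-poor monosubstituted alkene may convert slowly. Long peracid exposure would allow oxidation of the electron-rich rings or the alkyne, and acid-induced opening of the epoxide.

The fallback installs the epoxide before the ether bond and sets out from 5.
- The resolution is run in the opposite sense (Ti(OiPr)4, D-(−)-DIPT, substoichiometric t-BuOOH, stopped short of half conversion).
- The wanted (S)-carbinol is then the fast-reacting enantiomer and is isolated as the anti epoxy alcohol (R)-Ar[(S)-oxiran-2-yl]methanol F7.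
- Neutral O-alkylation with bromide 11 and Ag2O in CH2Cl2 gives the single-epimer epoxy propargyl ether F8. This is one of the two components of 14, so the route is rejoined at 14.
- The variant is held in reserve for two reasons: any basic alkylation invites Payne rearrangement, and the enantiomeric purity of a resolution product cannot be raised by over-conversion.

Further compounds
F1 | step 9 | vicinal diol from 13 (benzylic centre unchanged, both epimers at the new carbinol carbon) | COc1cc(C#CCO[C@H](c2cc(OC)c(OCc3ccccc3)c(OC)c2)C(O)CO)cc(OC)c1OCc1ccccc1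
F2 | step 9 | primary tert-butyldimethylsilyl ether of F1 | COc1cc(C#CCO[C@H](c2cc(OC)c(OCc3ccccc3)c(OC)c2)C(O)CO[Si](C)(C)C(C)(C)C)cc(OC)c1OCc1ccccc1
F3 | step 9 | imidazolylthiocarbonyl ester of F2 | COc1cc(C#CCO[C@H](c2cc(OC)c(OCc3ccccc3)c(OC)c2)C(CO[Si](C)(C)C(C)(C)C)OC(=S)n2ccnc2)cc(OC)c1OCc1ccccc1
F4 | step 9 | tert-butyldimethylsilyl ether of 18 | COc1cc(C=C2CO[C@H](c3cc(OC)c(OCc4ccccc4)c(OC)c3)[C@H]2CO[Si](C)(C)C(C)(C)C)cc(OC)c1OCc1ccccc1
F5 | step 11 | diol from 19 (tertiary OH on C4, secondary benzylic OH) | COc1cc(C(O)C2(O)CO[C@H](c3cc(OC)c(OCc4ccccc4)c(OC)c3)[C@H]2COC(=O)OCc2ccccc2)cc(OC)c1OCc1ccccc1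
F6 | step 11 | C4-hydroxy aryl ketone from F5 | COc1cc(C(=O)C2(O)CO[C@H](c3cc(OC)c(OCc4ccccc4)c(OC)c3)[C@H]2COC(=O)OCc2ccccc2)cc(OC)c1OCc1ccccc1
F7 | step 8 | (R)-[4-(benzyloxy)-3,5-dimethoxyphenyl][(S)-oxiran-2-yl]methanol | O[C@H](c1cc(OC)c(OCc2ccccc2)c(OC)c1)[C@@H]1CO1
F8 | step 8 | (R)-Ar[(S)-oxiran-2-yl]methyl 3-Ar-prop-2-ynyl ether (single epimer of 14) | COc1cc(C#CCO[C@H](c2cc(OC)c(OCc3ccccc3)c(OC)c2)[C@@H]2CO2)cc(OC)c1OCc1ccccc1
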